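**Assumptions and conventions**

- Assumption: (R)-pent-3-yn-2-ol is bought as the single enantiomer; if the furan-face selectivity in step 7 were opposite to the invertive, extended transition state assumed here, the (S)-alkynol would be used and nothing else changes.
- Convention: locants C1–C15 are those of the target throughout (C1 carbinol, C4/C5 epoxide, C6 ester, C7/C8 lactone fusion, C11–C13 methylene-lactone carbons, C14/C15 methyls). "Tricycle" means the (4+3) adduct skeleton: a C1–C5 bond (cyclopentane C1–C5) and an oxygen bridge C1–O–C8 across the seven-membered ring C1/C10/C9/C8/C7/C6/C5.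

**Retrosynthetic overview**

1. Target ⇐ C1 ketone reduction, C6 angeloylation and C6-OH-controlled epoxidation of a (4Z,9Z)-1-oxo-germacradien-12,8-olide.
2. Ten-membered ring ⇐ ring expansion: ether-assisted Grob fragmentation of a 5-7 fused, oxygen-bridged tricycle (C1–C5 cleaved, C4–OSiEt3 leaves), giving C1=O, C8–OH (then lactone) and the 4Z alkene.
3. Tricycle ⇐ intramolecular (4+3) cycloaddition of a furan-tethered epoxy enol silane; the C7 acrylate arm comes from enolate alkylation and methylenation, C6 from ketone reduction.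
4. Epoxy ketone ⇐ (R,Z)-allylic alcohol ⇐ B-alkyl Suzuki coupling of 3-methyl-2-vinylfuran with a Z-vinyl iodide made from (R)-pent-3-yn-2-ol.
5. Ring order: furan (bought) → cyclopentane plus oxa-bridged cycloheptenone (one step) → ten-membered carbocycle → γ-lactone → epoxide.

**Route**

Step 1
Reactants: 1 3-methylfuran-2-carbaldehyde
Product: 2 3-methyl-2-vinylfuran
Conditions: Ph3PCH3Br, KOtBu, THF, 0 °C to rt
Reagents that add atoms: methyltriphenylphosphonium bromide, C[P+](c1ccccc1)(c1ccccc1)c1ccccc1.[Br-]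
Why: Wittig methylenation of a non-enolisable aldehyde; no stereocentre is formed.

Step 2
Reactants: 3 (R)-pent-3-yn-2-ol
Product: 5 (R,Z)-4-iodopent-3-en-2-ol, via cyclic vinylalanate 4 (not isolated)
Conditions: Red-Al, THF, 0 °C to rt; I2, THF, −78 °C
Reagents that add atoms: iodine, II
Why: Hydroxyl-directed trans-hydroalumination puts aluminium on the distal alkyne carbon and iodinolysis with retention gives the Z-iodide (iodine cis to the carbinol carbon); the carbinol stereocentre is untouched.

Step 3
Reactants: 2 3-methyl-2-vinylfuran; 5 (R,Z)-4-iodopent-3-en-2-ol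
Product: 7 (R,Z)-4-methyl-6-(3-methylfuran-2-yl)hex-3-en-2-ol, via alkylborane 6 (not isolated)
Conditions: 9-BBN, THF, 0 °C to rt; then 5, PdCl2(dppf) (5 mol %), AsPh3, Cs2CO3, DMF–H2O, rt
Reagents that add atoms: none
Why: Anti-Markovnikov hydroboration followed by B-alkyl Suzuki–Miyaura coupling with retention at the vinyl iodide places the furylethyl chain cis to the carbinol carbon (Z) and tolerates the free hydroxyl.

Step 4
Reactants: 7 (R,Z)-4-methyl-6-(3-methylfuran-2-yl)hex-3-en-2-ol
Product: 8 (R)-1-[(2S,3R)-3-methyl-3-[2-(3-methylfuran-2-yl)ethyl]oxiran-2-yl]ethan-1-ol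
Conditions: VO(acac)2 (5 mol %), t-BuOOH, CH2Cl2, 0 °C
Reagents that add atoms: tert-butyl hydroperoxide, CC(C)(C)OO
Why: Vanadium-catalysed hydroxyl-directed epoxidation in which A(1,3) strain from the cis chain holds the carbinol H in the alkene plane, so oxygen is delivered to the OH face of that conformer and the threo epoxy alcohol results (about 6:1; the erythro isomer is removed by chromatography because it would erode the ee after step 5).

Step 5
Reactants: 8 (R)-1-[(2S,3R)-3-methyl-3-[2-(3-methylfuran-2-yl)ethyl]oxiran-2-yl]ethan-1-ol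
Product: 9 1-[(2R,3R)-3-methyl-3-[2-(3-methylfuran-2-yl)ethyl]oxiran-2-yl]ethan-1-one
Conditions: Dess–Martin periodinane, CH2Cl2, 0 °C to rt
Reagents that add atoms: none
Why: Dess–Martin oxidation removes the now superfluous carbinol centre without touching the cis-epoxide, whose two stereocentres carry the chirality forward.

Step 6
Reactants: 9 1-[(2R,3R)-3-methyl-3-[2-(3-methylfuran-2-yl)ethyl]oxiran-2-yl]ethan-1-one
Product: 10 triethylsilyl enol ether of 9 (terminal C6=C7 enol silane)
Conditions: TESOTf, Et3N, CH2Cl2, −78 to 0 °C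
Reagents that add atoms: triethylsilyl triflate, CC[Si](CC)(CC)OS(=O)(=O)C(F)(F)F
Why: Soft enolisation and O-silylation is regiospecific because only the methyl side can enolise (the other α-carbon is the epoxide CH).

Step 7
Reactants: 10 triethylsilyl enol ether of 9
Product: 11 (1S,4R,5S,8R)-tricycle 6-ketone with 4-OSiEt3 and C9=C10 (C14 on C10; C15 on C4)
Conditions: TESOTf (10 mol %), CH2Cl2, −78 °C
Reagents that add atoms: none
Why: Intramolecular (4+3) cycloaddition of an epoxy enol silane with the tethered furan, in which silyl triflate activates the epoxide, furan C1 attacks C5 anti to the breaking C5–O bond (inversion) through the extended transition state while C7 bonds to C8, so that cyclopentane and oxa-bridged cycloheptenone form together, C1, C5 and C8 are set, and the retained C4–OSiEt3 bond lies anti-periplanar to the new C1–C5 bond.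

Step 8
Reactants: 11 tricycle 6-ketone; 12 methyl bromoacetate
Product: 15 (1S,4R,5S,7R,8S)-tricycle 6-ketone with equatorial 7-CH2CO2Me and 4-OSiEt3, via ketone enolate 13 (not isolated), via product enolate 14 (not isolated)
Conditions: LDA (1.05 equiv), THF, −78 °C; 12, DMPU, −78 to −40 °C; LDA (1.1 equiv), −78 °C; AcOH, −78 °C
Reagents that add atoms: none
Why: Kinetic enolate alkylation at the less substituted α-carbon C7 (C5 is tertiary and hindered), then re-enolisation and kinetic protonation from the exo face (anti to the C9=C10 bridge) leaves the acetate arm equatorial, which is the C7 configuration of the later trans-lactone.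

Step 9
Reactants: 15 tricycle keto ester
Product: 16 (1S,4R,5S,6S,7S,8S)-tricycle 6-alcohol (equatorial OH, trans to the C7 arm)
Conditions: SmI2 (2.5 equiv), MeOH, THF, −78 °C
Reagents that add atoms: none
Why: Single-electron (samarium diiodide) ketone reduction under thermodynamic control gives the equatorial C6 alcohol trans to the C7 arm (hydride reagents would attack from the exo face and give the axial epimer); the product is silylated at once to forestall 6,12-lactonisation.

Step 10
Reactants: 16 tricycle 6-alcohol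
Product: 17 (1S,4R,5S,6S,7R,8S)-tricycle 6-OTBS ether
Conditions: TBSOTf, 2,6-lutidine, CH2Cl2, −78 °C
Reagents that add atoms: tert-butyldimethylsilyl triflate, CC(C)(C)[Si](C)(C)OS(=O)(=O)C(F)(F)F
Why: Silyl protection of the only free hydroxyl keeps O6 out of lactone formation and distinguishes it from the tertiary C4 silyl ether that will be the leaving group.

Step 11
Reactants: 17 tricycle 6-OTBS ether
Product: 21 (1S,4R,5S,6S,7R,8S)-tricycle with 7-[1-(methoxycarbonyl)ethenyl], 6-OTBS and 4-OSiEt3, via ester enolate 18 (not isolated), via Mannich base 19 (not isolated), via ammonium iodide 20 (not isolated)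
Conditions: LDA, THF, −78 °C; CH2=NMe2+ I−, −78 °C to rt; MeI, MeOH, rt; DBU, CH2Cl2, rt
Reagents that add atoms: Eschenmoser's salt, C=[N+](C)C.[I-]
Why: Ester-enolate Mannich reaction with Eschenmoser's salt, N-methylation and E1cB elimination (α-methylenation) works cleanly because the ester α-CH2 is the only acidic site once C6 is an ether; C11 becomes sp2, so no stereocentre arises.

Step 12
Reactants: 21 tricycle acrylate
Product: 24 (4Z,9Z,6R,7R,8S)-6-(tert-butyldimethylsilyloxy)-1-oxogermacra-4,9,11(13)-trien-12,8-olide, via oxocarbenium triflate 22 (not isolated), via hydroxy enone 23 (not isolated)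
Conditions: TMSOTf (1.2 equiv), 2,6-di-tert-butyl-4-methylpyridine, CH2Cl2, −78 to −40 °C; H2O–THF, 0 °C; PPTS (cat.), CH2Cl2, rt
Reagents that add atoms: water, O
Why: Proposed new method: silylation of the tertiary C4 silyl-ether oxygen by TMSOTf turns it into a disiloxane leaving group that is anti-periplanar to the C1–C5 bond (fixed by the invertive epoxide opening of step 7), so its departure is synchronised with C1–C5 cleavage pushed by a lone pair of the bridging ether oxygen (an ether-assisted cationic Grob fragmentation, closest known types being the Grob/Wharton fragmentation of 1,3-diol monosulfonates and the acid-induced cleavage of 1,3-diols with a tertiary carbinol), which expands the 5-7 system to the ten-membered ring, gives the 4Z alkene stereospecifically (C3 and C6 are already cis about C4–C5) and leaves a C1 oxocarbenium ion that water turns into the C1 ketone and the C8 hydroxyl, the latter closing the trans-lactone onto the acrylate ester (no new stereocentre; C6, C7 and C8 are carried through).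

Step 13
Reactants: 24 silyl ether lactone
Product: 25 (4Z,9Z,6R,7S,8S)-6-hydroxy-1-oxogermacra-4,9,11(13)-trien-12,8-olide
Conditions: HF·pyridine, pyridine, THF, 0 °C to rt
Reagents that add atoms: none
Why: Fluoride-mediated desilylation frees the C6 hydroxyl without touching the lactone, the enone or the methylene group.

Step 14
Reactants: 25 hydroxy dienone lactone
Product: 26 (4R,5S,6S,7S,8S,9Z)-4,5-epoxy-6-hydroxy-1-oxogermacra-9,11(13)-dien-12,8-olide
Conditions: Ti(OiPr)4 (1.2 equiv), L-(+)-DIPT (1.4 equiv), t-BuOOH, 4 Å MS, CH2Cl2, −20 °C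
Reagents that add atoms: tert-butyl hydroperoxide, CC(C)(C)OO
Why: Sharpless titanium–tartrate epoxidation in the matched sense, since this carbinol configuration is the fast-reacting one with L-(+)-tartrate and gives the erythro epoxy alcohol, which is the required cis-4,5-epoxide syn to O6 (4R,5S); the enone and methylene-lactone alkenes are inert to the Ti-alkoxide-bound oxidant.

Step 15
Reactants: 26 epoxy alcohol; 27 angelic acid
Product: 29 (4R,5S,6S,7R,8S,9Z)-6-angeloyloxy-4,5-epoxy-1-oxogermacra-9,11(13)-dien-12,8-olide, via mixed anhydride 28 (not isolated)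
Conditions: 27, 2,4,6-trichlorobenzoyl chloride, Et3N, toluene, rt; then 26, 75 °C
Reagents that add atoms: none
Why: Yamaguchi mixed-anhydride esterification without DMAP acylates the only hydroxyl and avoids the angelate-to-tiglate isomerisation seen under nucleophilic catalysis.

Step 16
Reactants: 29 angelate ketone
Product: 30 CNP0191628.1 [(1R,4R,5S,6S,7R,8S,9Z)-6-angeloyloxy-4,5-epoxy-1-hydroxygermacra-9,11(13)-dien-12,8-olide]
Conditions: (S)-Me-CBS (0.5 equiv), catecholborane, toluene, −78 °C
Reagents that add atoms: none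
Why: Corey–Bakshi–Shibata reduction of the enone carbonyl, in which the alkenyl side (C10) is the large group for the (S)-oxazaborolidine so that hydride delivery gives the 1R alcohol 1,2-selectively without touching the methylene lactone, the epoxide or the angelate.

**Compound list**

1 | 3-methylfuran-2-carbaldehyde | O=Cc1occc1C | starting material
2 | 3-methyl-2-vinylfuran | C=Cc1occc1C | intermediate
3 | (R)-pent-3-yn-2-ol | C[C@@H](O)C#CC | starting material
4 | sodium (5R)-2,2-bis(2-methoxyethoxy)-3,5-dimethyl-2,5-dihydro-1,2-oxaaluminol-2-uide (cyclic Z-vinylalanate) | C[C@H]1O[Al-](OCCOC)(OCCOC)C(C)=C1.[Na+] | intermediate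
5 | (R,Z)-4-iodopent-3-en-2-ol | C[C@@H](O)/C=C(\I)C | intermediate
6 | 9-[2-(3-methylfuran-2-yl)ethyl]-9-borabicyclo[3.3.1]nonane | Cc1ccoc1CCB1C2CCCC1CCC2 | intermediate
7 | (R,Z)-4-methyl-6-(3-methylfuran-2-yl)hex-3-en-2-ol | C[C@@H](O)/C=C(\CCc1occc1C)C | intermediate
8 | (R)-1-[(2S,3R)-3-methyl-3-[2-(3-methylfuran-2-yl)ethyl]oxiran-2-yl]ethan-1-ol (threo) | C[C@@H](O)[C@@H]1O[C@]1(C)CCc1occc1C | intermediate
9 | 1-[(2R,3R)-3-methyl-3-[2-(3-methylfuran-2-yl)ethyl]oxiran-2-yl]ethan-1-one (cis-epoxy ketone) | CC(=O)[C@@H]1O[C@]1(C)CCc1occc1C | intermediate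
10 | triethyl({1-[(2R,3R)-3-methyl-3-[2-(3-methylfuran-2-yl)ethyl]oxiran-2-yl]ethenyl}oxy)silane | C=C(O[Si](CC)(CC)CC)[C@@H]1O[C@]1(C)CCc1occc1C | intermediate
11 | (1S,4R,5S,8R)-tricycle: 6-ketone, 4-OSiEt3, C9=C10, C1–O–C8 bridge | O=C1C[C@H]2O[C@@]3(C(C)=C2)CC[C@@](C)(O[Si](CC)(CC)CC)[C@@H]13 | intermediate
12 | methyl bromoacetate | COC(=O)CBr | starting material
13 | lithium C6=C7 enolate of 11 | [Li]OC1=C[C@H]2O[C@@]3(C(C)=C2)CC[C@@](C)(O[Si](CC)(CC)CC)[C@@H]13 | intermediate
14 | lithium C6=C7 enolate of 15 | [Li]OC1=C(CC(=O)OC)[C@H]2O[C@@]3(C(C)=C2)CC[C@@](C)(O[Si](CC)(CC)CC)[C@@H]13 | intermediate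
15 | (1S,4R,5S,7R,8S)-tricycle: 6-ketone, 7-CH2CO2Me (equatorial, syn to the C9=C10 bridge), 4-OSiEt3 | O=C1[C@H](CC(=O)OC)[C@H]2O[C@@]3(C(C)=C2)CC[C@@](C)(O[Si](CC)(CC)CC)[C@@H]13 | intermediate
16 | (1S,4R,5S,6S,7S,8S)-tricycle: 6-OH (equatorial), 7-CH2CO2Me, 4-OSiEt3 | O[C@H]1[C@H](CC(=O)OC)[C@H]2O[C@@]3(C(C)=C2)CC[C@@](C)(O[Si](CC)(CC)CC)[C@@H]13 | intermediate
17 | (1S,4R,5S,6S,7R,8S)-tricycle: 6-OTBS, 7-CH2CO2Me, 4-OSiEt3 | CC(C)(C)[Si](C)(C)O[C@H]1[C@H](CC(=O)OC)[C@H]2O[C@@]3(C(C)=C2)CC[C@@](C)(O[Si](CC)(CC)CC)[C@@H]13 | intermediate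
18 | lithium ester enolate of 17 | CC(C)(C)[Si](C)(C)O[C@H]1[C@H](C=C(O[Li])OC)[C@H]2O[C@@]3(C(C)=C2)CC[C@@](C)(O[Si](CC)(CC)CC)[C@@H]13 | intermediate
19 | Mannich base of 17 (C11–CH2NMe2, C11 epimers) | CC(C)(C)[Si](C)(C)O[C@H]1[C@H](C(CN(C)C)C(=O)OC)[C@H]2O[C@@]3(C(C)=C2)CC[C@@](C)(O[Si](CC)(CC)CC)[C@@H]13 | intermediate
20 | trimethylammonium iodide of 19 | CC(C)(C)[Si](C)(C)O[C@H]1[C@H](C(C[N+](C)(C)C)C(=O)OC)[C@H]2O[C@@]3(C(C)=C2)CC[C@@](C)(O[Si](CC)(CC)CC)[C@@H]13.[I-] | intermediate
21 | (1S,4R,5S,6S,7R,8S)-tricycle: 7-[1-(methoxycarbonyl)ethenyl], 6-OTBS, 4-OSiEt3 | CC(C)(C)[Si](C)(C)O[C@H]1[C@H](C(=C)C(=O)OC)[C@H]2O[C@@]3(C(C)=C2)CC[C@@](C)(O[Si](CC)(CC)CC)[C@@H]13 | intermediate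
22 | ring-expanded C1 oxocarbenium triflate (C1=O+–C8 bridge on the ten-membered ring; 4Z; 6R,7R,8S; 6-OTBS; 7-acrylate) | C=C(C(=O)OC)[C@H]1[C@H](O[Si](C)(C)C(C)(C)C)/C=C(/C)CCC2=[O+][C@H]1C=C2C.[O-]S(=O)(=O)C(F)(F)F | intermediate
23 | methyl (4Z,9Z,6R,7R,8S)-6-(tert-butyldimethylsilyloxy)-8-hydroxy-1-oxogermacra-4,9,11(13)-trien-12-oate (in equilibrium with its C1 lactol) | C=C(C(=O)OC)[C@H]1[C@H](O[Si](C)(C)C(C)(C)C)/C=C(/C)CCC(=O)/C(C)=C\[C@@H]1O | intermediate
24 | (4Z,9Z,6R,7R,8S)-6-(tert-butyldimethylsilyloxy)-1-oxogermacra-4,9,11(13)-trien-12,8-olide | C=C1C(=O)O[C@H]2/C=C(/C)C(=O)CC/C(C)=C\[C@@H](O[Si](C)(C)C(C)(C)C)[C@H]12 | intermediate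
25 | (4Z,9Z,6R,7S,8S)-6-hydroxy-1-oxogermacra-4,9,11(13)-trien-12,8-olide | C=C1C(=O)O[C@H]2/C=C(/C)C(=O)CC/C(C)=C\[C@@H](O)[C@H]12 | intermediate
26 | (4R,5S,6S,7S,8S,9Z)-4,5-epoxy-6-hydroxy-1-oxogermacra-9,11(13)-dien-12,8-olide | C=C1C(=O)O[C@H]2/C=C(/C)C(=O)CC[C@@]3(C)O[C@H]3[C@@H](O)[C@H]12 | intermediate
27 | angelic acid [(Z)-2-methylbut-2-enoic acid] | C/C=C(/C)C(=O)O | starting material
28 | angelic 2,4,6-trichlorobenzoic anhydride | C/C=C(/C)C(=O)OC(=O)c1c(Cl)cc(Cl)cc1Cl | intermediate
29 | (4R,5S,6S,7R,8S,9Z)-6-angeloyloxy-4,5-epoxy-1-oxogermacra-9,11(13)-dien-12,8-olide | C=C1C(=O)O[C@H]2/C=C(/C)C(=O)CC[C@@]3(C)O[C@H]3[C@@H](OC(=O)/C(C)=C\C)[C@H]12 | intermediate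
30 | CNP0191628.1, (1R,4R,5S,6S,7R,8S,9Z)-6-angeloyloxy-4,5-epoxy-1-hydroxygermacra-9,11(13)-dien-12,8-olide | C=C1C(=O)O[C@H]2/C=C(/C)[C@H](O)CC[C@@]3(C)O[C@H]3[C@@H](OC(=O)/C(C)=C\C)[C@H]12 | target

**Step count**

Total: 16 steps. Longest linear sequence: 15 steps (3 → 30, steps 2–16); step 1 is a one-step branch.

**Three steps most likely to fail, with fallbacks**

Step 12 (the proposed new ring expansion). Risks are ionisation of the bridging allylic C1–O bond instead of C4–O, simple E1 loss of a proton from C4, and dehydration of lactol 23 towards a bridged furan. The fallback uses known chemistry and replaces the one-pot silyl-ether ionisation by a two-operation route through an isolated carbinol with a protic trigger. It sets out from 21: HF·pyridine in pyridine/THF at 0 °C cleaves the tertiary triethylsilyl ether while the secondary TBS ether stays, giving the C4 tertiary alcohol F1. F1 is then submitted to the long-known acid-induced fragmentation of 1,3-diol derivatives that carry a tertiary carbinol (retro-Prins type; camphorsulfonic acid, wet nitromethane, 0 °C), with water as the leaving group. This gives hydroxy enone 23, where the fallback comes back to the route (lactonisation to 24 as in step 12).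

Step 14 (epoxidation on the flexible ten-membered ring). Z-type secondary allylic alcohols react slowly with the titanium–tartrate reagent, and the C6-OH may not fully control the face. The fallback sets out from 25 and comes back at 26, changing from reagent control to substrate control: VO(acac)2/t-BuOOH hydroxyl-directed epoxidation, which gives cis epoxy alcohols with eight- and nine-membered Z-cycloalkenols. It needs no new compound: none F0.

Step 16 (C1 reduction). The macrocycle may override the catalyst, or the Lewis-basic groups may slow the oxazaborolidine. The fallback sets out from 29 and uses substrate control plus correction: Luche reduction (NaBH4, CeCl3·7H2O, MeOH, −78 °C) gives either 30 directly or its C1 epimer, 1-epi-target F2. F2 is inverted by Mitsunobu reaction with formic acid (PPh3, DIAD, THF, 0 °C) to the 1R formate, 1-O-formyl target F3. Mild methanolysis of F3 (KHCO3, MeOH, 0 °C; angelate and lactone survive) returns to the route at 30.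

**Further compounds**

F1 | step 12 | tricycle 21 with free tertiary C4-OH (6-OTBS, 7-[1-(methoxycarbonyl)ethenyl]) | CC(C)(C)[Si](C)(C)O[C@H]1[C@H](C(=C)C(=O)OC)[C@H]2O[C@@]3(C(C)=C2)CC[C@@](C)(O)[C@@H]13
F0 | step 14 | none | none
F2 | step 16 | (1S)-epimer of 30 | C=C1C(=O)O[C@H]2/C=C(/C)[C@@H](O)CC[C@@]3(C)O[C@H]3[C@@H](OC(=O)/C(C)=C\C)[C@H]12
F3 | step 16 | 1-O-formate of 30 (1R) | C=C1C(=O)O[C@H]2/C=C(/C)[C@H](OC=O)CC[C@@]3(C)O[C@H]3[C@@H](OC(=O)/C(C)=C\C)[C@H]12
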